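**Plan**
- Retrosynthetic cuts: the carboxyl group back to a vinyl group, and the allyl–ring bond back to a cyclohexanone enol ether; the two cyclohexane bonds flanking the cis ring fusion (Diels–Alder on a spiro unsaturated δ-lactone); the lactone C=C (intramolecular Wittig) and the CH2OH on the spiro carbon (aldol with CH2O); then the bridgehead CH–CMe2 bond (C1–C8) of the 8,8-dimethyl-6-oxabicyclo[3.2.1]octan-3-one; last the oxepine C=C (Knoevenagel), the ether C–O (O–H insertion) and the carbinol C–C bond (vinylogous aldol).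
- Forward ring order: tetrahydrooxepin-5-one, then oxolane and cyclohexanone together (the bicyclo[3.2.1] core), then the spiro δ-lactone, then the cyclohexane, then the side chain.
- Enabling feature: in the oxepinone the ring O–CH2 unit on one side and the CH2–C(=O) unit on the other hold the isopropenyl carbon on C7 and the alkylidene β-carbon C3 in a 1,4 relation across the ring, so a tertiary radical at that carbon can bond only to C3 and only cis.
- Stereochemistry: the carbinol carbon comes from a catalytic asymmetric vinylogous Mukaiyama aldol; the bridgehead CH is relayed from it through the ring; the spiro carbon is set by attack anti to the axial methyl of the CMe2 bridge; the ring-fusion CH pair by Diels–Alder approach anti to that bridge; the ring carbon bearing the side chain by equilibration to equatorial; the side-chain methine by the iridium catalyst.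

Key step: step 6

Remark: in steps 2 and 12 the ligand enantiomer is the one that gives the configuration drawn; the sense named in step 2 is by analogy and would be confirmed on the first run.

**Route**

Step 1
Reactants: 1 2,2,6-trimethyl-4H-1,3-dioxin-4-one
Product: 2 [(2,2-dimethyl-6-methylidene-6H-1,3-dioxin-4-yl)oxy]trimethylsilane
Conditions: LiN(iPr)2, THF, −78 °C; Me3SiCl
Reagents that add atoms: chlorotrimethylsilane, C[Si](C)(C)Cl
Why: γ-Deprotonation of the vinylogous ester and O-silylation of the dienolate (silyl dienol ether formation) is the standard entry to this nucleophile, and no stereocentre is formed.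

Step 2
Reactants: 2 [(2,2-dimethyl-6-methylidene-6H-1,3-dioxin-4-yl)oxy]trimethylsilane; 3 methacrolein
Product: 5 (R)-6-(2-hydroxy-3-methylbut-3-en-1-yl)-2,2-dimethyl-4H-1,3-dioxin-4-one, via O-silyl aldol adduct 4 (not isolated)
Conditions: Cu(OTf)2 (2 mol%), (S)-Tol-BINAP (2.2 mol%), Bu4N(Ph3SiF2) (4 mol%), THF, −78 °C; then CF3CO2H, THF/H2O
Reagents that add atoms: none
Why: Catalytic enantioselective vinylogous Mukaiyama aldol addition of the silyl dienolate to an α-branched enal, a substrate class known for chiral copper–bisphosphine dienolate catalysis, should set the carbinol stereocentre (R) under ligand control.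

Step 3
Reactants: 5 (R)-6-(2-hydroxy-3-methylbut-3-en-1-yl)-2,2-dimethyl-4H-1,3-dioxin-4-one
Product: 6 ethyl 2-{[(2R)-1-(2,2-dimethyl-4-oxo-4H-1,3-dioxin-6-yl)-3-methylbut-3-en-2-yl]oxy}acetate
Conditions: N2CHCO2Et (1.5 equiv, slow addition), Rh2(OAc)4 (1 mol%), CH2Cl2, 25 °C
Reagents that add atoms: ethyl diazoacetate, CCOC(=O)C=[N+]=[N-]
Why: Rhodium-carbenoid O–H insertion etherifies the base-sensitive β-hydroxy dioxinone under neutral conditions, O–H insertion being faster than cyclopropanation of the 1,1-disubstituted alkene, and the stereocentre is untouched.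

Step 4
Reactants: 6 ethyl 2-{[(2R)-1-(2,2-dimethyl-4-oxo-4H-1,3-dioxin-6-yl)-3-methylbut-3-en-2-yl]oxy}acetate
Product: 7 2-{[(2R)-1-(2,2-dimethyl-4-oxo-4H-1,3-dioxin-6-yl)-3-methylbut-3-en-2-yl]oxy}acetaldehyde
Conditions: iBu2AlH (1.1 equiv), CH2Cl2, −78 °C; MeOH, aq. potassium sodium tartrate
Reagents that add atoms: none
Why: Partial reduction of an α-alkoxy ester with iBu2AlH stops at the chelated hemiacetal aluminate at −78 °C and should spare the less electrophilic vinylogous ester of the dioxinone.

Step 5
Reactants: 7 2-{[(2R)-1-(2,2-dimethyl-4-oxo-4H-1,3-dioxin-6-yl)-3-methylbut-3-en-2-yl]oxy}acetaldehyde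
Product: 9 S-ethyl (7R)-5-oxo-7-(prop-1-en-2-yl)-2,5,6,7-tetrahydrooxepine-4-carbothioate, via keto thioester aldehyde 8 (not isolated)
Conditions: EtSH (10 equiv), PhMe, 110 °C, sealed tube; evaporate; piperidine (0.2 equiv), AcOH (0.2 equiv), 4 Å MS, CH2Cl2, 25 °C
Reagents that add atoms: ethanethiol, CCS
Why: Thermal retro-[4+2] of the dioxinone gives an acylketene that the thiol traps as the β-keto thioester, and amine-catalysed intramolecular Knoevenagel condensation with the tethered aldehyde then closes the seven-membered ring, whose endocyclic alkene can only be cis.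

Step 6
Reactants: 9 S-ethyl (7R)-5-oxo-7-(prop-1-en-2-yl)-2,5,6,7-tetrahydrooxepine-4-carbothioate
Product: 10 S-ethyl (1S,5R)-8,8-dimethyl-3-oxo-6-oxabicyclo[3.2.1]octane-2-carbothioate (C2 epimers in equilibrium with the enol)
Conditions: Fe(acac)3 (30 mol%), PhSiH3 (2.5 equiv), EtOH/HOCH2CH2OH (5:1), 60 °C
Reagents that add atoms: none
Why: An iron hydride formed from Fe(acac)3 and PhSiH3 transfers a hydrogen atom to the CH2 terminus of the isopropenyl group, the resulting tertiary radical adds across the ring to the β-carbon (C3) of the alkylidene keto thioester, and the dicarbonyl-stabilised radical is reduced to the iron enolate and protonated by ethanol. The closest known reaction type is the hydrogen-atom-transfer-initiated reductive coupling of unactivated alkenes with Michael acceptors in its intramolecular (Giese cyclisation) form, and the topology matches the closure of (cyclohept-4-enyl)methyl radicals to bicyclo[3.2.1]octanes. The one new bond closes two rings at once: the oxolane (radical carbon, C7, O1, C2, C3 of the oxepine) in a 5-exo-trig mode and the cyclohexanone (radical carbon, C7, C6, C5, C4, C3) in a 6-endo-trig mode. The new bridgehead stereocentre (C1 of the product) is fixed by the existing carbinol centre (C5), because the one-atom bridge can span the two ring carbons only cis, while the thioester-bearing C2 forms as an epimer/enol mixture that converges in step 7. The step needs hydrogen-atom transfer to the electron-rich 1,1-disubstituted alkene and not to the electron-poor alkylidene, and attack at C3 and not at C4. Both follow from the polarity match of a nucleophilic tertiary radical with the β-carbon of a doubly activated acceptor.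

Step 7
Reactants: 10 S-ethyl (1S,5R)-8,8-dimethyl-3-oxo-6-oxabicyclo[3.2.1]octane-2-carbothioate
Product: 11 S-ethyl (1R,2R,5R)-2-(hydroxymethyl)-8,8-dimethyl-3-oxo-6-oxabicyclo[3.2.1]octane-2-carbothioate
Conditions: 37% aq. CH2O (3 equiv), KHCO3 (0.2 equiv), THF, 0 → 25 °C
Reagents that add atoms: formaldehyde, C=O
Why: Aldol hydroxymethylation of the β-keto thioester occurs only at the doubly activated C2, and the electrophile should enter on the face of the O–CH2 bridge because the other face lies under the axial methyl of the CMe2 bridge, which sets the quaternary centre with CH2OH equatorial and the thioester axial.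

Step 8
Reactants: 11 S-ethyl (1R,2R,5R)-2-(hydroxymethyl)-8,8-dimethyl-3-oxo-6-oxabicyclo[3.2.1]octane-2-carbothioate
Product: 12 (1R,2S,5R)-2-(hydroxymethyl)-8,8-dimethyl-3-oxo-6-oxabicyclo[3.2.1]octane-2-carbaldehyde
Conditions: Et3SiH (3 equiv), 10% Pd/C (5 mol%), acetone, 25 °C
Reagents that add atoms: none
Why: Fukuyama reduction converts the thioester into the aldehyde under neutral conditions that leave the ketone, the ether and the free alcohol alone and cannot epimerise the non-enolisable quaternary centre.

Step 9
Reactants: 12 (1R,2S,5R)-2-(hydroxymethyl)-8,8-dimethyl-3-oxo-6-oxabicyclo[3.2.1]octane-2-carbaldehyde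
Product: 14 (1R,2S,5R)-8,8-dimethyl-2'H-spiro[6-oxabicyclo[3.2.1]octane-2,3'-pyran]-3,6'-dione (lactone CH2 equatorial, lactone CH= axial on the bicyclic ketone), via phosphorane ester 13 (not isolated)
Conditions: Ph3P=C=C=O (1.2 equiv), PhMe, 90 °C
Reagents that add atoms: ketenylidenetriphenylphosphorane, O=C=C=P(c1ccccc1)(c1ccccc1)c1ccccc1
Why: Addition of the primary alcohol to the cumulated ylide gives a stabilised ester phosphorane that closes the α,β-unsaturated δ-lactone by intramolecular Wittig olefination of the aldehyde, the hindered ketone being inert to a stabilised ylide and the ring enforcing the cis alkene.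

Step 10
Reactants: 14 (1R,2S,5R)-8,8-dimethyl-2'H-spiro[6-oxabicyclo[3.2.1]octane-2,3'-pyran]-3,6'-dione; 15 2-(trimethylsilyloxy)buta-1,3-diene
Product: 16 cis-fused cycloadduct: 6-(trimethylsilyloxy)-4a,5,8,8a-tetrahydro-1H-isochromen-1-one spiro-linked at C4 to C2 of the 8,8-dimethyl-6-oxabicyclo[3.2.1]octan-3-one, ring-fusion hydrogens on the face of the bicyclic bridgehead C1
Conditions: 15 (5 equiv), CH2Cl2, 12 kbar, 25 °C; non-aqueous work-up
Reagents that add atoms: none
Why: In this Diels–Alder cycloaddition the 2-silyloxy group directs the para regiochemistry (diene CH2 next to C–OSi bonds to the lactone β-carbon), the cyclic Z-dienophile gives the cis ring fusion, and the diene should approach the lactone face away from the CMe2 bridge (axial methyl against axial hydrogen flanking the β-carbon), which leaves both ring-fusion hydrogens on the side of the bridgehead CH.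

Step 11
Reactants: 17 (E)-but-2-en-1-ol
Product: 18 (E)-but-2-en-1-yl methyl carbonate
Conditions: ClCO2Me (1.2 equiv), pyridine (1.5 equiv), CH2Cl2, 0 °C
Reagents that add atoms: methyl chloroformate, COC(=O)Cl
Why: Acylation of a primary allylic alcohol with a chloroformate is routine and creates no stereocentre.

Step 12
Reactants: 16 cis-fused silyl enol ether cycloadduct; 18 (E)-but-2-en-1-yl methyl carbonate
Product: 20 the 6-oxo-octahydroisochromen-1-one carrying an equatorial (2S)-but-3-en-2-yl group at C7 (trans to the spiro carbon across the ring), spiro-linked as in 16, via epimeric allyl ketones 19 (not isolated)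
Conditions: [Ir(cod)Cl]2 (2 mol%), binaphthol-derived N,N-bis(1-phenylethyl)phosphoramidite ligand (4 mol%), CsF (0.4 equiv), ZnF2 (0.5 equiv), DME, 50 °C; then DBU (0.2 equiv), CH2Cl2, 25 °C
Reagents that add atoms: none
Why: Iridium-catalysed asymmetric allylic alkylation of the fluoride-activated silyl enol ether gives the branched product regiospecifically at the enol ether carbon with the methyl-bearing stereocentre set by the ligand, and DBU then equilibrates the ring α-carbon to the equatorial epimer.

Step 13
Reactants: 20 equatorial allyl ketone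
Product: 21 the 4-methylbenzenesulfonylhydrazone of the cyclohexanone carbonyl of 20
Conditions: TsNHNH2 (1.05 equiv), MeOH, 25 °C
Reagents that add atoms: 4-methylbenzenesulfonohydrazide, Cc1ccc(cc1)S(=O)(=O)NN
Why: Hydrazone condensation should select the unhindered cyclohexanone carbonyl over the bicyclic ketone flanked by the quaternary spiro carbon, and the α-centre stays equatorial.

Step 14
Reactants: 21 tosylhydrazone
Product: 22 the spiro keto lactone with a (2S)-but-3-en-2-yl group on the cyclohexane (all ring stereocentres as in the target)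
Conditions: catecholborane (1.5 equiv), CHCl3, 0 °C; then NaOAc·3H2O, 60 °C
Reagents that add atoms: none
Why: Hydride reduction of the tosylhydrazone, sulfinate elimination and loss of N2 from the diazene (a mild Wolff–Kishner-type deoxygenation) should give the methylene without touching the lactone, the remaining ketone or the vinyl group.

Step 15
Reactants: 22 vinyl compound
Product: 24 target acid CNP0152427.2, via aldehyde 23 (not isolated)
Conditions: O3, CH2Cl2, −78 °C; Me2S; then NaClO2, NaH2PO4, 2-methylbut-2-ene, tBuOH/H2O, 0 °C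
Reagents that add atoms: ozone, O=[O+][O-]; sodium chlorite, [Na+].[O-]Cl=O
Why: Ozonolysis of the only alkene and buffered Pinnick oxidation of the aldehyde without isolation should deliver the carboxylic acid without epimerising the carbon next to it.

**Compound list**

1 | 2,2,6-trimethyl-4H-1,3-dioxin-4-one | CC1=CC(=O)OC(C)(C)O1 | starting material
2 | [(2,2-dimethyl-6-methylidene-6H-1,3-dioxin-4-yl)oxy]trimethylsilane | C=C1C=C(O[Si](C)(C)C)OC(C)(C)O1 | intermediate
3 | methacrolein | CC(=C)C=O | starting material
4 | (R)-2,2-dimethyl-6-[3-methyl-2-(trimethylsilyloxy)but-3-en-1-yl]-4H-1,3-dioxin-4-one | CC(=C)[C@H](O[Si](C)(C)C)CC1=CC(=O)OC(C)(C)O1 | intermediate (not isolated)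
5 | (R)-6-(2-hydroxy-3-methylbut-3-en-1-yl)-2,2-dimethyl-4H-1,3-dioxin-4-one | CC(=C)[C@H](O)CC1=CC(=O)OC(C)(C)O1 | intermediate
6 | ethyl 2-{[(2R)-1-(2,2-dimethyl-4-oxo-4H-1,3-dioxin-6-yl)-3-methylbut-3-en-2-yl]oxy}acetate | CC(=C)[C@H](OCC(=O)OCC)CC1=CC(=O)OC(C)(C)O1 | intermediate
7 | 2-{[(2R)-1-(2,2-dimethyl-4-oxo-4H-1,3-dioxin-6-yl)-3-methylbut-3-en-2-yl]oxy}acetaldehyde | CC(=C)[C@H](OCC=O)CC1=CC(=O)OC(C)(C)O1 | intermediate
8 | S-ethyl (5R)-6-methyl-3-oxo-5-(2-oxoethoxy)hept-6-enethioate | CCSC(=O)CC(=O)C[C@@H](OCC=O)C(C)=C | intermediate (not isolated)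
9 | S-ethyl (7R)-5-oxo-7-(prop-1-en-2-yl)-2,5,6,7-tetrahydrooxepine-4-carbothioate | CCSC(=O)C1=CCO[C@@H](C(C)=C)CC1=O | intermediate
10 | S-ethyl (1S,5R)-8,8-dimethyl-3-oxo-6-oxabicyclo[3.2.1]octane-2-carbothioate (C2 epimers/enol) | CCSC(=O)C1C(=O)C[C@H]2OC[C@@H]1C2(C)C | intermediate
11 | S-ethyl (1R,2R,5R)-2-(hydroxymethyl)-8,8-dimethyl-3-oxo-6-oxabicyclo[3.2.1]octane-2-carbothioate | CCSC(=O)[C@]1(CO)C(=O)C[C@H]2OC[C@@H]1C2(C)C | intermediate
12 | (1R,2S,5R)-2-(hydroxymethyl)-8,8-dimethyl-3-oxo-6-oxabicyclo[3.2.1]octane-2-carbaldehyde | O=C[C@]1(CO)C(=O)C[C@H]2OC[C@@H]1C2(C)C | intermediate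
13 | (triphenylphosphoranylidene)acetate ester of the CH2OH group of 12 | O=C[C@]1(COC(=O)C=P(c2ccccc2)(c2ccccc2)c2ccccc2)C(=O)C[C@H]3OC[C@@H]1C3(C)C | intermediate (not isolated)
14 | (1R,2S,5R)-8,8-dimethyl-2'H-spiro[6-oxabicyclo[3.2.1]octane-2,3'-pyran]-3,6'-dione | O=C1C=C[C@]2(CO1)C(=O)C[C@H]3OC[C@@H]2C3(C)C | intermediate
15 | 2-(trimethylsilyloxy)buta-1,3-diene | C=CC(=C)O[Si](C)(C)C | starting material
16 | cis-fused Diels–Alder adduct, silyl enol ether (ring-fusion H atoms on the face of bridgehead C1 of the bicycle) | C[Si](C)(C)OC1=CC[C@@H]2C(=O)OC[C@]3(C(=O)C[C@H]4OC[C@@H]3C4(C)C)[C@@H]2C1 | intermediate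
17 | (E)-but-2-en-1-ol | C/C=C/CO | starting material
18 | (E)-but-2-en-1-yl methyl carbonate | C/C=C/COC(=O)OC | intermediate
19 | α-[(2S)-but-3-en-2-yl] cyclohexanone, both epimers at the ring α-carbon | C[C@@H](C=C)C1C(=O)C[C@@H]2[C@H](C1)C(=O)OC[C@]21C(=O)C[C@H]2OC[C@@H]1C2(C)C | intermediate (not isolated)
20 | α-[(2S)-but-3-en-2-yl] cyclohexanone, equatorial epimer (trans to the spiro carbon) | C[C@@H](C=C)[C@@H]1C(=O)C[C@@H]2[C@H](C1)C(=O)OC[C@]21C(=O)C[C@H]2OC[C@@H]1C2(C)C | intermediate
21 | 4-methylbenzenesulfonylhydrazone of the cyclohexanone carbonyl of 20 | C[C@@H](C=C)[C@@H]1C(=NNS(=O)(=O)c3ccc(C)cc3)C[C@@H]2[C@H](C1)C(=O)OC[C@]21C(=O)C[C@H]2OC[C@@H]1C2(C)C | intermediate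
22 | deoxygenated vinyl compound (target skeleton with CH=CH2 in place of CO2H) | C[C@@H](C=C)[C@@H]1CC[C@@H]2[C@H](C1)C(=O)OC[C@]21C(=O)C[C@H]2OC[C@@H]1C2(C)C | intermediate
23 | aldehyde corresponding to the target acid | C[C@@H](C=O)[C@@H]1CC[C@@H]2[C@H](C1)C(=O)OC[C@]21C(=O)C[C@H]2OC[C@@H]1C2(C)C | intermediate (not isolated)
24 | target acid CNP0152427.2 | C[C@@H](C(=O)O)[C@@H]1CC[C@@H]2[C@H](C1)C(=O)OC[C@]21C(=O)C[C@H]2OC[C@@H]1C2(C)C | target

**Step count and risks**

Total steps: 15. Longest linear sequence: 14 (steps 1–10 and 12–15, from 1 to 24).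

Steps most likely to fail:

1. Step 6. The tertiary radical may be reduced, or the alkylidene may be consumed by the hydride system, before the transannular bond forms. Fallback, from 9 back to 10: Markovnikov addition of dry HBr (CH2Cl2, −40 °C) to the isopropenyl group would give S-ethyl (7R)-7-(2-bromopropan-2-yl)-5-oxo-2,5,6,7-tetrahydrooxepine-4-carbothioate F1. Bromine abstraction in a silane chain ((Me3Si)3SiH, Et3B, air, PhMe, 25 °C) then generates the same tertiary radical without any metal hydride. After cyclisation the dicarbonyl radical takes hydrogen from the silane to give 10.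

2. Step 5. The free aldehyde may be consumed by the acylketene or the thiol, or intermolecular condensation may outrun closure of the seven-membered ring. Fallback, from 7 back to 9: the aldehyde is masked first (HC(OMe)3, pyridinium 4-methylbenzenesulfonate, MeOH) as 6-[(2R)-2-(2,2-dimethoxyethoxy)-3-methylbut-3-en-1-yl]-2,2-dimethyl-4H-1,3-dioxin-4-one F2. Thermolysis with EtSH then gives the isolable S-ethyl (5R)-5-(2,2-dimethoxyethoxy)-6-methyl-3-oxohept-6-enethioate F3. The ring is closed in a separate operation at high dilution with TiCl4 and pyridine (THF, 0 °C), by Mukaiyama-type addition of the titanium enolate to the oxocarbenium ion from the acetal and loss of methanol, to give 9.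

3. Step 10. Cycloaddition at the neopentyl β-carbon may be too slow, with erosion of facial selectivity or loss of the silyl enol ether. Fallback, from 14 back to 20: the far more nucleophilic (E)-1-methoxy-3-(trimethylsilyloxy)buta-1,3-diene (PhMe, 110 °C) would give the 8-methoxy silyl enol ether cycloadduct F4, which is not isolated. Dilute HCl converts it into the cis-fused enone, 4a,5,8a-trihydro-1H-isochromene-1,6-dione spiro-linked as in 16, F5. Regiospecific 1,4-hydrosilylation (RhCl(PPh3)3, Et3SiH, PhMe, 50 °C) gives the triethylsilyl enol ether analogue of 16 F6, which takes the place of 16 under the conditions of step 12 and gives 20.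

**Further compounds**

F1 | step 6 | S-ethyl (7R)-7-(2-bromopropan-2-yl)-5-oxo-2,5,6,7-tetrahydrooxepine-4-carbothioate | CCSC(=O)C1=CCO[C@@H](C(C)(C)Br)CC1=O
F2 | step 5 | 6-[(2R)-2-(2,2-dimethoxyethoxy)-3-methylbut-3-en-1-yl]-2,2-dimethyl-4H-1,3-dioxin-4-one | CC(=C)[C@H](OCC(OC)OC)CC1=CC(=O)OC(C)(C)O1
F3 | step 5 | S-ethyl (5R)-5-(2,2-dimethoxyethoxy)-6-methyl-3-oxohept-6-enethioate | CCSC(=O)CC(=O)C[C@@H](OCC(OC)OC)C(C)=C
F4 | step 10 | 8-methoxy-6-(trimethylsilyloxy) cycloadduct (cis-fused, spiro-linked as in 16) | C[Si](C)(C)OC1=CC(OC)[C@@H]2C(=O)OC[C@]3(C(=O)C[C@H]4OC[C@@H]3C4(C)C)[C@@H]2C1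
F5 | step 10 | cis-fused enone, 4a,5,8a-trihydro-1H-isochromene-1,6-dione spiro-linked as in 16 | O=C1C=C[C@@H]2C(=O)OC[C@]3(C(=O)C[C@H]4OC[C@@H]3C4(C)C)[C@@H]2C1
F6 | step 10 | triethylsilyl enol ether analogue of 16 | CC[Si](CC)(CC)OC1=CC[C@@H]2C(=O)OC[C@]3(C(=O)C[C@H]4OC[C@@H]3C4(C)C)[C@@H]2C1
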